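**Retrosynthetic overview**
- The cyclohexenone is opened across C(=O)–Cα and Cα=Cβ into a bicyclic δ-enol lactone plus a 3-oxido-3-methylbutyl carbanion. The enone C=O and the tertiary carbinol are 1,4-related (dissonant), so this bond needs a d3, homoenolate-type donor (Fujimoto–Belleau annulation).
- The enol lactone comes from a δ-keto acid, made by strain-driven retro-Claisen fission of a 2-acylcyclobutanone, itself a Claisen product of a cyclobutanone and a chromanylacetate.
- The cyclobutanone comes from ozonolysis of the adduct of a catalytic enantioselective allenoate [2+2] on 1,2-dimethylcyclopentene, which sets both quaternary carbons.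
- The chroman ester comes from an enantioselective oxypalladation/carbonylation of an alkenylphenol, made by Negishi coupling of a bromophenol.
- Ring order: sacrificial cyclobutane, then chroman ring, then dihydropyranone (enol lactone), then cyclohexenone.

Assumption: the catalyst, ligand and auxiliary antipodes named are taken to give the enantiomers drawn (if a sense is opposite, the mirror-image catalyst is used), and compounds 1, 2, 5, 7 and 15 are bought.

**Step 1**
Reactants: 1 1,2-dimethylcyclopentene; 2 ethyl buta-2,3-dienoate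
Product: 3 ethyl (2E)-2-[(1S,5S)-1,5-dimethylbicyclo[3.2.0]heptan-6-ylidene]acetate
Conditions: 1 (3 equiv), (3aS)-1-(2-methylphenyl)-3,3-diphenyltetrahydro-1H,3H-pyrrolo[1,2-c][1,3,2]oxazaborole (20 mol %), AlBr3 (16 mol %), CH2Cl2, −20 °C to rt
Reagents that add atoms: none
Why: Lewis-acid-catalysed allenoate–alkene [2+2] cycloaddition in its enantioselective oxazaborolidine/AlBr3 form; the alkene reacts suprafacially so the two methyl-bearing quaternary carbons are necessarily cis, and the chiral Lewis acid on the allenoate decides which alkene carbon bonds to the central allene carbon, giving (1S,5S).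

**Step 2**
Reactants: 3 ethyl (2E)-2-[(1S,5S)-1,5-dimethylbicyclo[3.2.0]heptan-6-ylidene]acetate
Product: 4 (1S,5S)-1,5-dimethylbicyclo[3.2.0]heptan-6-one
Conditions: O3, CH2Cl2/MeOH, −78 °C; then Me2S, −78 °C to rt
Reagents that add atoms: ozone, [O-][O+]=O
Why: Ozonolysis with reductive work-up cleaves the only C=C and unmasks the cyclobutanone, leaving the quaternary centres untouched.

**Step 3**
Reactants: 5 4-methoxy-2-methylphenol
Product: 6 2-bromo-4-methoxy-6-methylphenol
Conditions: N-bromosuccinimide (1.0 equiv), i-Pr2NH (10 mol %), CH2Cl2, 0 °C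
Reagents that add atoms: N-bromosuccinimide, O=C1CCC(=O)N1Br
Why: Amine-catalysed ortho-selective electrophilic bromination; the N-bromoamine is delivered by hydrogen bonding to the phenol OH, and the para position is blocked.

**Step 4**
Reactants: 6 2-bromo-4-methoxy-6-methylphenol; 7 4-bromo-2-methylbut-1-ene
Product: 9 4-methoxy-2-methyl-6-(3-methylbut-3-en-1-yl)phenol, via (3-methylbut-3-en-1-yl)zinc bromide 8 (not isolated)
Conditions: 7, Zn dust, LiCl, THF, 40 °C; then 6 (0.45 equiv), Pd(OAc)2 (2 mol %), dicyclohexyl(2',6'-dimethoxybiphenyl-2-yl)phosphine (4 mol %), THF, rt to 40 °C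
Reagents that add atoms: none
Why: Negishi sp2–sp3 cross-coupling on zerovalent palladium formed in situ; the bulky biaryl phosphine suppresses β-hydride elimination of the primary alkyl, and the free phenol is tolerated because one extra equivalent of 8 is sacrificed to its O–H.

**Step 5**
Reactants: 9 4-methoxy-2-methyl-6-(3-methylbut-3-en-1-yl)phenol
Product: 10 methyl 2-[(2R)-6-methoxy-2,8-dimethyl-3,4-dihydro-2H-chromen-2-yl]acetate
Conditions: Pd(OCOCF3)2 (5 mol %), 2,2'-bis[(4R)-4-benzyl-4,5-dihydro-1,3-oxazol-2-yl]-1,1'-binaphthalene ((R,R)-Bn-BOXAX, 20 mol %), p-benzoquinone (4 equiv), CO (1 atm), MeOH, rt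
Reagents that add atoms: carbon monoxide, [C-]#[O+]; methanol, CO
Why: Tietze-type enantioselective domino Wacker oxypalladation/carbonylation; the chiral divalent palladium complex selects the alkene face for 6-exo attack of the phenol and so sets C2 as R, and the resulting alkyl–palladium has no β-hydrogen, so it inserts CO and is methanolysed.

**Step 6**
Reactants: 4 (1S,5S)-1,5-dimethylbicyclo[3.2.0]heptan-6-one; 10 methyl 2-[(2R)-6-methoxy-2,8-dimethyl-3,4-dihydro-2H-chromen-2-yl]acetate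
Product: 12 (1S,5S,7RS)-7-{2-[(2R)-6-methoxy-2,8-dimethyl-3,4-dihydro-2H-chromen-2-yl]acetyl}-1,5-dimethylbicyclo[3.2.0]heptan-6-one, via lithium enolate of the cyclobutanone 11 (not isolated)
Conditions: 4 (1.1 equiv), LiN(SiMe3)2 (2.2 equiv), THF, −78 °C; then 10, −78 to 0 °C; AcOH quench
Reagents that add atoms: none
Why: Crossed Claisen condensation; 4 can enolise only toward C7 because C5 is quaternary, the β-diketonate formed pulls the equilibrium, and the ketone enolate is too weak a base to deprotonate the ester, which protects C2 from retro-oxa-Michael opening.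

**Step 7**
Reactants: 12 (1S,5S,7RS)-7-{2-[(2R)-6-methoxy-2,8-dimethyl-3,4-dihydro-2H-chromen-2-yl]acetyl}-1,5-dimethylbicyclo[3.2.0]heptan-6-one
Product: 13 (1S,2S)-2-{3-[(2R)-6-methoxy-2,8-dimethyl-3,4-dihydro-2H-chromen-2-yl]-2-oxopropyl}-1,2-dimethylcyclopentane-1-carboxylic acid
Conditions: LiOH·H2O (2 equiv), THF/H2O 3:1, 0 °C to rt; then 1 M HCl to pH 3
Reagents that add atoms: lithium hydroxide, [Li+].[OH-]
Why: Retro-Claisen ring fission; hydroxide adds to the strained cyclobutanone carbonyl and the C6–C7 bond breaks with release of ring strain, expelling the ketone enolate, while the quaternary centres are not involved.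

**Step 8**
Reactants: 13 (1S,2S)-2-{3-[(2R)-6-methoxy-2,8-dimethyl-3,4-dihydro-2H-chromen-2-yl]-2-oxopropyl}-1,2-dimethylcyclopentane-1-carboxylic acid
Product: 14 (4aS,7aS)-3-{[(2R)-6-methoxy-2,8-dimethyl-3,4-dihydro-2H-chromen-2-yl]methyl}-4a,7a-dimethyl-5,6,7,7a-tetrahydrocyclopenta[c]pyran-1(4aH)-one
Conditions: Ac2O, NaOAc (0.5 equiv), 90 °C
Reagents that add atoms: none
Why: Enol-lactonisation of a δ-keto acid through the mixed anhydride (Turner conditions); the endocyclic enol lactone is favoured, and the exocyclic isomer would serve equally in the next step.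

**Step 9**
Reactants: 15 4-bromo-2-methylbutan-2-ol
Product: 16 [(4-bromo-2-methylbutan-2-yl)oxy]triethylsilane
Conditions: Et3SiOSO2CF3 (1.1 equiv), 2,6-lutidine (1.5 equiv), CH2Cl2, 0 °C
Reagents that add atoms: triethylsilyl trifluoromethanesulfonate, CC[Si](CC)(CC)OS(=O)(=O)C(F)(F)F
Why: Silylation of a tertiary alcohol with a silyl triflate masks the OH so that the bromide can be turned into a Grignard reagent.

**Step 10**
Reactants: 14 (4aS,7aS)-3-{[(2R)-6-methoxy-2,8-dimethyl-3,4-dihydro-2H-chromen-2-yl]methyl}-4a,7a-dimethyl-5,6,7,7a-tetrahydrocyclopenta[c]pyran-1(4aH)-one; 16 [(4-bromo-2-methylbutan-2-yl)oxy]triethylsilane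
Product: 19 (3aS,7aS)-5-(2-hydroxy-2-methylpropyl)-6-{[(2R)-6-methoxy-2,8-dimethyl-3,4-dihydro-2H-chromen-2-yl]methyl}-3a,7a-dimethyl-1,2,3,3a,7,7a-hexahydro-4H-inden-4-one, via silyloxyalkyl Grignard reagent 17 (not isolated), via open-chain diketone silyl ether 18 (not isolated)
Conditions: 16, Mg turnings, I2 (cat.), THF, rt; add 17 (1.3 equiv) to 14, THF, −78 to −20 °C; aq NH4Cl; then TsOH·H2O (0.5 equiv), THF/H2O 9:1, 55 °C
Reagents that add atoms: none
Why: Fujimoto–Belleau annulation in which the Grignard carbon, a d3 (homoenolate-type) donor β to the masked carbinol carbon and so of reversed polarity, acylates the lactone carbonyl (both carbons are acceptor sites in normal reactivity), the hindered neopentyl ketone resists a second addition, and acid then drives the only unhindered six-ring aldol (Cα onto the chromanylmethyl ketone), dehydration and desilylation without forming or touching a stereocentre.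

**Compound list**
1 | 1,2-dimethylcyclopentene | CC1=C(C)CCC1 | starting material
2 | ethyl buta-2,3-dienoate | C=C=CC(=O)OCC | starting material
3 | ethyl (2E)-2-[(1S,5S)-1,5-dimethylbicyclo[3.2.0]heptan-6-ylidene]acetate | CCOC(=O)/C=C1/[C@@]2(C)CCC[C@@]2(C)C1 | intermediate
4 | (1S,5S)-1,5-dimethylbicyclo[3.2.0]heptan-6-one (cis-fused) | O=C1[C@@]2(C)CCC[C@@]2(C)C1 | intermediate
5 | 4-methoxy-2-methylphenol | COc1ccc(O)c(C)c1 | starting material
6 | 2-bromo-4-methoxy-6-methylphenol | COc1cc(C)c(O)c(Br)c1 | intermediate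
7 | 4-bromo-2-methylbut-1-ene | C=C(C)CCBr | starting material
8 | (3-methylbut-3-en-1-yl)zinc bromide | C=C(C)CC[Zn]Br | intermediate (not isolated)
9 | 4-methoxy-2-methyl-6-(3-methylbut-3-en-1-yl)phenol | COc1cc(C)c(O)c(CCC(C)=C)c1 | intermediate
10 | methyl 2-[(2R)-6-methoxy-2,8-dimethyl-3,4-dihydro-2H-chromen-2-yl]acetate | COc1cc(C)c2c(c1)CC[C@](C)(CC(=O)OC)O2 | intermediate
11 | lithium (1S,5S)-1,5-dimethylbicyclo[3.2.0]hept-6-en-6-olate | [Li+].[O-]C1[C@@]2(C)CCC[C@@]2(C)C=1 | intermediate (not isolated)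
12 | (1S,5S,7RS)-7-{2-[(2R)-6-methoxy-2,8-dimethyl-3,4-dihydro-2H-chromen-2-yl]acetyl}-1,5-dimethylbicyclo[3.2.0]heptan-6-one (C7 epimers, largely enolised) | COc1cc(C)c2c(c1)CC[C@](C)(CC(=O)C1C(=O)[C@@]3(C)CCC[C@]31C)O2 | intermediate
13 | (1S,2S)-2-{3-[(2R)-6-methoxy-2,8-dimethyl-3,4-dihydro-2H-chromen-2-yl]-2-oxopropyl}-1,2-dimethylcyclopentane-1-carboxylic acid | COc1cc(C)c2c(c1)CC[C@](C)(CC(=O)C[C@]1(C)CCC[C@]1(C)C(=O)O)O2 | intermediate
14 | (4aS,7aS)-3-{[(2R)-6-methoxy-2,8-dimethyl-3,4-dihydro-2H-chromen-2-yl]methyl}-4a,7a-dimethyl-5,6,7,7a-tetrahydrocyclopenta[c]pyran-1(4aH)-one | COc1cc(C)c2c(c1)CC[C@](C)(CC1=C[C@]3(C)CCC[C@]3(C)C(=O)O1)O2 | intermediate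
15 | 4-bromo-2-methylbutan-2-ol | CC(C)(O)CCBr | starting material
16 | [(4-bromo-2-methylbutan-2-yl)oxy]triethylsilane | CC[Si](CC)(CC)OC(C)(C)CCBr | intermediate
17 | {3-methyl-3-[(triethylsilyl)oxy]butyl}magnesium bromide | CC[Si](CC)(CC)OC(C)(C)CC[Mg]Br | intermediate (not isolated)
18 | 1-[(1S,2S)-2-{3-[(2R)-6-methoxy-2,8-dimethyl-3,4-dihydro-2H-chromen-2-yl]-2-oxopropyl}-1,2-dimethylcyclopentyl]-4-methyl-4-[(triethylsilyl)oxy]pentan-1-one | COc1cc(C)c2c(c1)CC[C@](C)(CC(=O)C[C@]1(C)CCC[C@]1(C)C(=O)CCC(C)(C)O[Si](CC)(CC)CC)O2 | intermediate (not isolated)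
19 | (3aS,7aS)-5-(2-hydroxy-2-methylpropyl)-6-{[(2R)-6-methoxy-2,8-dimethyl-3,4-dihydro-2H-chromen-2-yl]methyl}-3a,7a-dimethyl-1,2,3,3a,7,7a-hexahydro-4H-inden-4-one (CNP0224132.1) | COc1cc(C)c2c(c1)CC[C@](C)(CC1=C(CC(C)(C)O)C(=O)[C@@]3(C)CCC[C@@]3(C)C1)O2 | target

**Totals**
Total step count: 10. Longest linear sequence: 7 (steps 3, 4, 5, 6, 7, 8, 10).

**Three steps most likely to fail**

Step 1 is the least certain, because the enantioselective allenoate [2+2] has not been shown on a tetrasubstituted, symmetric alkene and both yield and ee are open. The fallback sets out from 1 and comes back at 4, replacing catalyst control by a chiral auxiliary on a ketene equivalent. (2R,5R)-2,5-Dimethylpyrrolidine is acetylated (AcCl, Et3N) to 1-[(2R,5R)-2,5-dimethylpyrrolidin-1-yl]ethan-1-one F1. Treating it with (CF3SO2)2O and 2,4,6-collidine in 1,2-dichloroethane gives (2R,5R)-1-ethenylidene-2,5-dimethylpyrrolidin-1-ium trifluoromethanesulfonate F2. This keteniminium salt adds to 1 to give (2R,5R)-1-[(1S,5S)-1,5-dimethylbicyclo[3.2.0]heptan-6-ylidene]-2,5-dimethylpyrrolidin-1-ium trifluoromethanesulfonate F3, and aqueous NaHCO3 hydrolysis gives 4 directly.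

Step 6 may fail because ester Claisen condensations of lithium enolates can be slow, and any enolisation on the chroman side risks β-aryloxy elimination and loss of C2 integrity. The fallback sets out from 10 and comes back at 12, replacing acylation by aldol addition and oxidation. i-Bu2AlH (CH2Cl2, −78 °C) reduces 10 to 2-[(2R)-6-methoxy-2,8-dimethyl-3,4-dihydro-2H-chromen-2-yl]acetaldehyde F4. Fast aldol addition of enolate 11 at −78 °C gives (1S,5S)-7-{1-hydroxy-2-[(2R)-6-methoxy-2,8-dimethyl-3,4-dihydro-2H-chromen-2-yl]ethyl}-1,5-dimethylbicyclo[3.2.0]heptan-6-one F5, and Dess–Martin periodinane with NaHCO3 gives 12.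

Step 10 carries three risks: the lactone carbonyl is neopentylic, the aldol needs acid that must not dehydrate the tertiary alcohol, and enolate equilibration could open the chroman. The fallback sets out from 14 and 16 and comes back at 19, closing the ring by olefination instead of aldol condensation.
- Arbuzov reaction of 16 with P(OMe)3 (110 °C) gives dimethyl {3-methyl-3-[(triethylsilyl)oxy]butyl}phosphonate F6.
- n-BuLi (THF, −78 °C) gives lithium 1-(dimethoxyphosphoryl)-3-methyl-3-[(triethylsilyl)oxy]butan-1-ide F7.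
- Two equivalents of F7 open 14 to dimethyl {1-[(1S,2S)-2-{3-[(2R)-6-methoxy-2,8-dimethyl-3,4-dihydro-2H-chromen-2-yl]-2-oxopropyl}-1,2-dimethylcyclopentyl]-4-methyl-1-oxo-4-[(triethylsilyl)oxy]pentan-2-yl}phosphonate F8.
- LiCl/i-Pr2NEt in MeCN deprotonates only the ketophosphonate and closes the ring by intramolecular Horner–Wadsworth–Emmons reaction to (3aS,7aS)-6-{[(2R)-6-methoxy-2,8-dimethyl-3,4-dihydro-2H-chromen-2-yl]methyl}-3a,7a-dimethyl-5-{2-methyl-2-[(triethylsilyl)oxy]propyl}-1,2,3,3a,7,7a-hexahydro-4H-inden-4-one F9.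
- Bu4NF in THF gives 19.

**Further compounds**
F1 | step 1 | 1-[(2R,5R)-2,5-dimethylpyrrolidin-1-yl]ethan-1-one | C[C@@H]1CC[C@@H](C)N1C(C)=O
F2 | step 1 | (2R,5R)-1-ethenylidene-2,5-dimethylpyrrolidin-1-ium trifluoromethanesulfonate | C[C@@H]1CC[C@@H](C)[N+]1=C=C.[O-]S(=O)(=O)C(F)(F)F
F3 | step 1 | (2R,5R)-1-[(1S,5S)-1,5-dimethylbicyclo[3.2.0]heptan-6-ylidene]-2,5-dimethylpyrrolidin-1-ium trifluoromethanesulfonate | C[C@@H]1CC[C@@H](C)[N+]1=C1[C@@]2(C)CCC[C@@]2(C)C1.[O-]S(=O)(=O)C(F)(F)F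
F4 | step 6 | 2-[(2R)-6-methoxy-2,8-dimethyl-3,4-dihydro-2H-chromen-2-yl]acetaldehyde | COc1cc(C)c2c(c1)CC[C@](C)(CC=O)O2
F5 | step 6 | (1S,5S)-7-{1-hydroxy-2-[(2R)-6-methoxy-2,8-dimethyl-3,4-dihydro-2H-chromen-2-yl]ethyl}-1,5-dimethylbicyclo[3.2.0]heptan-6-one (diastereomer mixture at C7 and the carbinol) | COc1cc(C)c2c(c1)CC[C@](C)(CC(O)C1C(=O)[C@@]3(C)CCC[C@]31C)O2
F6 | step 10 | dimethyl {3-methyl-3-[(triethylsilyl)oxy]butyl}phosphonate | COP(=O)(OC)CCC(C)(C)O[Si](CC)(CC)CC
F7 | step 10 | lithium 1-(dimethoxyphosphoryl)-3-methyl-3-[(triethylsilyl)oxy]butan-1-ide | [Li+].COP(=O)(OC)[CH-]CC(C)(C)O[Si](CC)(CC)CC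
F8 | step 10 | dimethyl {1-[(1S,2S)-2-{3-[(2R)-6-methoxy-2,8-dimethyl-3,4-dihydro-2H-chromen-2-yl]-2-oxopropyl}-1,2-dimethylcyclopentyl]-4-methyl-1-oxo-4-[(triethylsilyl)oxy]pentan-2-yl}phosphonate | COc1cc(C)c2c(c1)CC[C@](C)(CC(=O)C[C@]1(C)CCC[C@]1(C)C(=O)C(CC(C)(C)O[Si](CC)(CC)CC)P(=O)(OC)OC)O2
F9 | step 10 | (3aS,7aS)-6-{[(2R)-6-methoxy-2,8-dimethyl-3,4-dihydro-2H-chromen-2-yl]methyl}-3a,7a-dimethyl-5-{2-methyl-2-[(triethylsilyl)oxy]propyl}-1,2,3,3a,7,7a-hexahydro-4H-inden-4-one | COc1cc(C)c2c(c1)CC[C@](C)(CC1=C(CC(C)(C)O[Si](CC)(CC)CC)C(=O)[C@@]3(C)CCC[C@@]3(C)C1)O2
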